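## Retrosynthetic overview
1. The last step is global O-demethylation of the dodecamethyl ether. No ring is built: all five benzene rings are bought with their oxygen pattern in place (A = 2,4,6-trioxygenated end; B, C, D = inner rings; E = 3,4,5-trioxygenated end).
2. All four disconnections are diaryl ether C–O bonds. Each is cut between the bridging oxygen, kept on the ring where two OMe groups flank it (a 2,6-dimethoxyphenol nucleophile), and the unhindered C1 of the next ring (iodide, bromide or boronate).
3. Rings E, D and C are joined in one flask (two C–O bonds). Unprotected 4-bromo-2,6-dimethoxyphenol serves as a nucleophile-then-electrophile linchpin.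
4. Ring B: the single unhindered C–H of the trimer (para position of ring C) is borylated and coupled in the same flask with the same bromophenol. This leaves a new C–Br handle.
5. Ring A (2,4,6-trimethoxyphenol) is put onto the tetramer bromide. Joining order of the rings: E to D, D to C, C to B, B to A.

Assumption: the target SMILES holds no stereocentre, stereoaxis or double-bond geometry. The molecule is achiral, so there is no enantiomer to control.

## Route

Step 1
Reactants: 1 5-iodo-1,2,3-trimethoxybenzene; 2 4-bromo-2,6-dimethoxyphenol; 3 2,6-dimethoxyphenol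
Product: 5 2-[3,5-dimethoxy-4-(3,4,5-trimethoxyphenoxy)phenoxy]-1,3-dimethoxybenzene (trimer C-D-E), via dimer bromide 4 (not isolated)
Conditions: 1 (1.15 equiv), 2 (1.0 equiv), CuI (10 mol%), picolinic acid (20 mol%), K3PO4 (2 equiv), DMSO, Ar, 80 °C, 16 h; then 3 (2 equiv), K3PO4 (2.5 equiv), 110 °C, 24 h
Reagents that add atoms: none
Why: Proposed new method: charge-gated ambiphilic-linchpin double Ullmann etherification, in which unprotected 2 enters as its potassium phenoxide, so its own C–Br bond (para to O−, an anionic substrate facing the anionic [Cu(picolinate)(OAr)]− resting state) is switched off and it acts only as O-nucleophile toward the far more reactive C–I bond of 1 (oxidative addition to monovalent copper, C–O reductive elimination from trivalent copper); O-arylation removes the charge and turns neutral 4 into an ordinary aryl bromide that is engaged only after 3 is added and the bath is raised to 110 °C, so one catalyst charge makes two C–O bonds in a defined order; the closest known reaction types are iodide-before-bromide sequential ligand-accelerated Ullmann etherification of bromoiodoarenes and substituent-effect chain-growth polycondensation of halophenoxides; no stereocentre is formed.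

Step 2
Reactants: 5 trimer C-D-E; 2 4-bromo-2,6-dimethoxyphenol
Product: 7 5-bromo-2-{3,5-dimethoxy-4-[3,5-dimethoxy-4-(3,4,5-trimethoxyphenoxy)phenoxy]phenoxy}-1,3-dimethoxybenzene (tetramer bromide B-C-D-E), via trimer boronate 6 (not isolated)
Conditions: [Ir(OMe)(cod)]2 (2 mol%), dtbpy (4 mol%), B2pin2 (1.0 equiv), THF, Ar, 80 °C, 16 h; evaporate; then 2 (3 equiv), Cu(OAc)2 (3 equiv), pyridine (6 equiv), B(OH)3 (2 equiv), 4 Å MS, MeCN, Ar, 65 °C, 24 h
Reagents that add atoms: bis(pinacolato)diboron, CC1(C)OB(OC1(C)C)B1OC(C)(C)C(C)(C)O1 (its Bpin group stands in 6 only and is gone in 7)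
Why: Proposed new method: one-flask sterically governed C–H aryloxylation, in which iridium-catalysed C–H borylation hits the only C–H bond of 5 without an ortho substituent (para to the ether oxygen of ring C; every H of rings D and E lies between two oxygen substituents) and the crude pinacol boronate 6 is coupled directly, without release of the boronic acid and without O2, with the di-ortho-methoxy phenol 2; acetate-assisted boron-to-copper transmetalation gives a divalent aryl-copper aryloxide, a second Cu(OAc)2 oxidises it by disproportionation to trivalent copper, C–O reductive elimination follows, the absence of O2 shuts down phenoxyl-radical chain oxidation of 2, and the C–Br bond is inert in this manifold; the closest known reaction type is sequential Hartwig–Miyaura C–H borylation and aerobic Chan–Lam–Evans etherification of simple arenes with unhindered phenols; no stereocentre is formed.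

Step 3
Reactants: 7 tetramer bromide B-C-D-E; 8 2,4,6-trimethoxyphenol
Product: 9 2-{3,5-dimethoxy-4-[3,5-dimethoxy-4-[3,5-dimethoxy-4-(3,4,5-trimethoxyphenoxy)phenoxy]phenoxy]phenoxy}-1,3,5-trimethoxybenzene (dodecamethyl ether of the target)
Conditions: 8 (2 equiv), CuI (20 mol%), picolinic acid (40 mol%), K3PO4 (3 equiv), degassed DMSO, Ar, 110 °C, 36 h
Reagents that add atoms: none
Why: Ligand-accelerated Ullmann etherification works here because the CuI/picolinic acid system suits di-ortho-substituted phenols, 7 carries one unhindered C–Br bond, 8 has no free ortho or para carbon for C-arylation, and strict exclusion of air protects the electron-rich phenoxide.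

Step 4
Reactants: 9 dodecamethyl ether of the target
Product: 10 2-{3,5-dihydroxy-4-[3,5-dihydroxy-4-[3,5-dihydroxy-4-(3,4,5-trihydroxyphenoxy)phenoxy]phenoxy]phenoxy}benzene-1,3,5-triol (CNP0308003.0)
Conditions: BBr3 (30 equiv), CH2Cl2, Ar, −78 °C to rt, 48 h; then MeOH, 0 °C, evaporate; Sephadex LH-20 (MeOH), Ar
Reagents that add atoms: none
Why: In this BBr3 aryl methyl ether cleavage boron binds each OMe oxygen and bromide attacks the methyl carbon, whereas the diaryl ether C–O bonds offer no sp3 carbon and survive, so all twelve OMe groups fall and the achiral target results.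

## Compound list
1 | 5-iodo-1,2,3-trimethoxybenzene (ring E) | COc1cc(I)cc(OC)c1OC | starting material
2 | 4-bromo-2,6-dimethoxyphenol (rings D and B) | COc1cc(Br)cc(OC)c1O | starting material
3 | 2,6-dimethoxyphenol (ring C) | COc1cccc(OC)c1O | starting material
4 | 5-bromo-1,3-dimethoxy-2-(3,4,5-trimethoxyphenoxy)benzene (dimer bromide D-E) | COc1cc(Br)cc(OC)c1Oc1cc(OC)c(OC)c(OC)c1 | intermediate
5 | 2-[3,5-dimethoxy-4-(3,4,5-trimethoxyphenoxy)phenoxy]-1,3-dimethoxybenzene (trimer C-D-E) | COc1cccc(OC)c1Oc1cc(OC)c(Oc2cc(OC)c(OC)c(OC)c2)c(OC)c1 | intermediate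
6 | 2-{4-[3,5-dimethoxy-4-(3,4,5-trimethoxyphenoxy)phenoxy]-3,5-dimethoxyphenyl}-4,4,5,5-tetramethyl-1,3,2-dioxaborolane (trimer boronate) | COc1cc(B2OC(C)(C)C(C)(C)O2)cc(OC)c1Oc1cc(OC)c(Oc2cc(OC)c(OC)c(OC)c2)c(OC)c1 | intermediate
7 | 5-bromo-2-{3,5-dimethoxy-4-[3,5-dimethoxy-4-(3,4,5-trimethoxyphenoxy)phenoxy]phenoxy}-1,3-dimethoxybenzene (tetramer bromide B-C-D-E) | COc1cc(Br)cc(OC)c1Oc1cc(OC)c(Oc2cc(OC)c(Oc3cc(OC)c(OC)c(OC)c3)c(OC)c2)c(OC)c1 | intermediate
8 | 2,4,6-trimethoxyphenol (ring A) | COc1cc(OC)c(O)c(OC)c1 | starting material
9 | 2-{3,5-dimethoxy-4-[3,5-dimethoxy-4-[3,5-dimethoxy-4-(3,4,5-trimethoxyphenoxy)phenoxy]phenoxy]phenoxy}-1,3,5-trimethoxybenzene | COc1cc(OC)c(Oc2cc(OC)c(Oc3cc(OC)c(Oc4cc(OC)c(Oc5cc(OC)c(OC)c(OC)c5)c(OC)c4)c(OC)c3)c(OC)c2)c(OC)c1 | intermediate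
10 | 2-{3,5-dihydroxy-4-[3,5-dihydroxy-4-[3,5-dihydroxy-4-(3,4,5-trihydroxyphenoxy)phenoxy]phenoxy]phenoxy}benzene-1,3,5-triol (achiral) | Oc1cc(O)c(Oc2cc(O)c(Oc3cc(O)c(Oc4cc(O)c(Oc5cc(O)c(O)c(O)c5)c(O)c4)c(O)c3)c(O)c2)c(O)c1 | target

## Step count and risks
Total step count: 4. Longest linear sequence: 4.

The three steps most likely to fail are steps 1, 2 and 4. Step 2 is the weakest. Steps 1 and 2 are the proposed new steps.

**Step 1 (new).**
- Risk: the iodide-over-bromide preference erodes, so 4 reacts with more 2 and gives higher oligomers, or left-over 1 consumes 3.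
- Fallback (known chemistry): it sets out from 2. Phenol 2 is O-arylated with bought 3,4,5-trimethoxyphenylboronic acid F1 under classical aerobic Chan–Lam–Evans conditions (Cu(OAc)2, pyridine, 4 Å MS, CH2Cl2, dry air, rt). A C–Br bond cannot react in this manifold.
- Return: the fallback comes back to the route at 4, which is now isolated and purified. A separate Ullmann etherification of pure 4 with 3 (CuI, picolinic acid, K3PO4, DMSO, 110 °C) then gives 5.

**Step 2 (new).**
- Risk: the pinacol boronate transmetalates slowly, Cu(OAc)2 oxidises 2, or 6 is lost by protodeboronation or hydroxylation.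
- Fallback (known chemistry): it sets out from 5. The C–H borylation is run alone and 6 is isolated. Copper-catalysed iododeboronation (CuI, 1,10-phenanthroline, KI, MeOH/H2O, air, 80 °C) gives the trimer iodide 5-iodo-2-[3,5-dimethoxy-4-(3,4,5-trimethoxyphenoxy)phenoxy]-1,3-dimethoxybenzene F2.
- Return: an iodide-selective Ullmann etherification of F2 with 2 (CuI, picolinic acid, K3PO4, DMSO, 80 °C), followed by isolation, comes back to the route at 7. The C–O bond is thus made in the reductive halide manifold instead of the oxidative boron manifold.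

**Step 4.**
- Risk: twelvefold cleavage stops short because boron aryloxides precipitate, and the free polyphenol is air-sensitive, binds borate and is hard to purify.
- Fallback: it sets out from 9. After the BBr3 cleavage and MeOH quench the free phenol is not isolated. The crude material is peracetylated (Ac2O, pyridine, DMAP) to the dodecaacetate F3.
- Purification and return: F3 is stable and is purified on silica gel, where under-demethylated material separates and is recycled. Acid methanolysis (HCl from AcCl in MeOH, Ar, rt) releases the phenols and comes back to the route at 10.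

## Further compounds
F1 | step 1 | 3,4,5-trimethoxyphenylboronic acid (bought) | COc1cc(B(O)O)cc(OC)c1OC
F2 | step 2 | 5-iodo-2-[3,5-dimethoxy-4-(3,4,5-trimethoxyphenoxy)phenoxy]-1,3-dimethoxybenzene (trimer iodide) | COc1cc(I)cc(OC)c1Oc1cc(OC)c(Oc2cc(OC)c(OC)c(OC)c2)c(OC)c1
F3 | step 4 | dodecaacetate of 10 | CC(=O)Oc1cc(OC(C)=O)c(Oc2cc(OC(C)=O)c(Oc3cc(OC(C)=O)c(Oc4cc(OC(C)=O)c(Oc5cc(OC(C)=O)c(OC(C)=O)c(OC(C)=O)c5)c(OC(C)=O)c4)c(OC(C)=O)c3)c(OC(C)=O)c2)c(OC(C)=O)c1
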